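**Retrosynthetic overview**

1. The target is (2S)-naringenin joined through C8–C8'' to apigenin. The six benzyl ethers of 23 come off last. Ring C of the flavanone half (O1–C2) comes from chalcone 22 by catalytic asymmetric oxa-Michael addition, and 22 from the ring A acetyl group of 19 and aldehyde 20.
2. The strategy rests on ring C'' of the flavone half: the C4'' carbonyl carbon lies between arene carbon C4a'' and the C3''=C2'' unit that carries the 4-hydroxyphenyl ring, and O1'' sits on C8a''. That is CO placed between an ortho-iodophenol and an arylacetylene, so C4a''–C4'', C4''–C3'' and O1''–C2'' are cut to iodophenol 13, CO 14 and alkyne 15.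
3. The regiochemistry of 13 is fixed by symmetry. The future ring A'' is carried as a 4-benzyloxy-2,6-dihydroxyphenyl ring whose two open positions are equivalent, so mono-iodination can give one constitution only. O5'' is benzylated, so only the phenol next to the biaryl bond can close ring C''.
4. The C8–C8'' bond is a Suzuki–Miyaura coupling of iodoacetophenone 4 (from 2,4,6-trihydroxyacetophenone) with boronic acid 10 (from phloroglucinol by lithiation between two MOM ethers). Benzyl is the permanent protecting group and MOM the temporary one.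
5. Order of ring formation: rings A and A'' are bought; biaryl bond (step 7); ring C'' (step 10); ring C with C2 (step 13).

Key step: step 10

Assumption: the target structure defines only C2 (S); the tetra-ortho-substituted C8–C8'' axis is undefined and is not controlled, so the 2S product may be a mixture of two atropisomers if rotation is slow.
Assumption: the quinidine-derived thiourea of step 13 is taken to deliver the 2S series; the sense is to be checked on the simple chalcone from 2 and 20, and the quinine-derived pseudoenantiomer is used if it is opposite.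

**Route**

Step 1
Reactants: 1 2,4,6-trihydroxyacetophenone
Product: 2 1-[2,4-bis(benzyloxy)-6-hydroxyphenyl]ethanone
Conditions: BnBr (2.1 eq), K2CO3, DMF, rt
Reagents that add atoms: benzyl bromide, BrCc1ccccc1
Why: Williamson etherification of the two free phenols; the third hydroxyl is hydrogen-bonded to the acetyl carbonyl and much less nucleophilic, so alkylation should stop at the bis-ether.

Step 2
Reactants: 2 1-[2,4-bis(benzyloxy)-6-hydroxyphenyl]ethanone
Product: 3 1-[4,6-bis(benzyloxy)-2-hydroxy-3-iodophenyl]ethanone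
Conditions: NIS (1.05 eq), DMF, rt, dark
Reagents that add atoms: N-iodosuccinimide, O=C1CCC(=O)N1I
Why: Electrophilic aromatic iodination; chelated 2-hydroxy-4,6-dialkoxyaryl ketones and the related 5-hydroxy-7-alkoxyflavones are known to be iodinated at the carbon ortho to the chelated hydroxyl and not para to it, which puts iodine at C3 where the biaryl bond is needed.

Step 3
Reactants: 3 1-[4,6-bis(benzyloxy)-2-hydroxy-3-iodophenyl]ethanone
Product: 4 1-[4,6-bis(benzyloxy)-3-iodo-2-(methoxymethoxy)phenyl]ethanone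
Conditions: NaH (1.2 eq), MOMCl (1.3 eq), DMF, 0 °C to rt
Reagents that add atoms: chloromethyl methyl ether, COCCl
Why: O-alkylation of the sodium phenoxide (Williamson type) masks the hindered phenol for the cross-coupling with a group that leaves later together with the MOM groups of the other ring.

Step 4
Reactants: 5 phloroglucinol
Product: 6 3,5-bis(methoxymethoxy)phenol
Conditions: MOMCl (2.0 eq), i-Pr2NEt (2.2 eq), THF/CH2Cl2, 0 °C to rt
Reagents that add atoms: chloromethyl methyl ether, COCCl
Why: Statistical O-alkylation of three equivalent hydroxyls with a hard electrophile that does not C-alkylate; at two equivalents the bis-ether should be the main component and is separated by chromatography from the mono- and tris-ethers, which is acceptable on this cheap starting material.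

Step 5
Reactants: 6 3,5-bis(methoxymethoxy)phenol
Product: 7 1-(benzyloxy)-3,5-bis(methoxymethoxy)benzene
Conditions: BnBr (1.2 eq), K2CO3, DMF, rt
Reagents that add atoms: benzyl bromide, BrCc1ccccc1
Why: Williamson etherification of the single free phenol installs the permanent group on the oxygen that becomes O5''.

Step 6
Reactants: 7 1-(benzyloxy)-3,5-bis(methoxymethoxy)benzene
Product: 10 [4-(benzyloxy)-2,6-bis(methoxymethoxy)phenyl]boronic acid, via aryllithium 8 (not isolated), via lithium aryltrimethoxyborate 9 (not isolated)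
Conditions: n-BuLi (1.1 eq), THF, 0 °C; B(OMe)3 (2 eq), −78 °C to rt; 1 M HCl to pH 6, 0 °C
Reagents that add atoms: trimethyl borate, COB(OC)OC; water, O
Why: Directed ortho-metalation: the ring carbon between the two chelating MOM ethers is the most acidic site (the benzyl ether is a weaker director and its benzylic protons react more slowly at 0 °C), and borate trapping with mild hydrolysis gives the boronic acid.

Step 7
Reactants: 4 1-[4,6-bis(benzyloxy)-3-iodo-2-(methoxymethoxy)phenyl]ethanone; 10 [4-(benzyloxy)-2,6-bis(methoxymethoxy)phenyl]boronic acid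
Product: 11 3-acetyl-4,4',6-tris(benzyloxy)-2,2',6'-tris(methoxymethoxy)biphenyl
Conditions: 10 (1.8 eq), Pd(OAc)2 (5 mol%), SPhos (10 mol%), K3PO4 (3 eq), toluene/H2O 10:1, 100 °C
Reagents that add atoms: none
Why: Suzuki–Miyaura coupling; dialkylbiarylphosphine ligands of the SPhos type are known to give tetra-ortho-substituted biaryls from 2,6-dialkoxyarylboronic acids, the aryl iodide is the reactive partner, and the ketone, benzyl ethers and MOM ethers are inert to aqueous phosphate.

Step 8
Reactants: 11 3-acetyl-4,4',6-tris(benzyloxy)-2,2',6'-tris(methoxymethoxy)biphenyl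
Product: 12 3-acetyl-4,4',6-tris(benzyloxy)-2,2',6'-trihydroxybiphenyl
Conditions: 3 M HCl, MeOH/THF, 45 °C
Reagents that add atoms: none
Why: Acid-catalysed acetal exchange with methanol should remove the three MOM groups while the benzyl ethers and the ketone stay.

Step 9
Reactants: 12 3-acetyl-4,4',6-tris(benzyloxy)-2,2',6'-trihydroxybiphenyl
Product: 13 3-acetyl-4,4',6-tris(benzyloxy)-2,2',6'-trihydroxy-3'-iodobiphenyl
Conditions: NIS (1.0 eq), MeCN/THF, −40 to 0 °C
Reagents that add atoms: N-iodosuccinimide, O=C1CCC(=O)N1I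
Why: Electrophilic aromatic iodination of the resorcinol ring, the most electron-rich ring; its two open positions C3' and C5' are equivalent, each ortho to one hydroxyl and para to the other, so the first iodination can give only this ortho-iodophenol, while one equivalent at low temperature limits di-iodination and the ring A C5–H on the acyl-bearing ring should react more slowly.

Step 10
Reactants: 13 3-acetyl-4,4',6-tris(benzyloxy)-2,2',6'-trihydroxy-3'-iodobiphenyl; 14 carbon monoxide; 15 1-(benzyloxy)-4-ethynylbenzene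
Product: 18 8-[3-acetyl-4,6-bis(benzyloxy)-2-hydroxyphenyl]-5-(benzyloxy)-2-[4-(benzyloxy)phenyl]-7-hydroxy-4H-chromen-4-one, via ynone 16 (not isolated), via enaminone 17 (not isolated)
Conditions: PdCl2(dppf) (5 mol%), CO (20 atm), 15 (1.5 eq), Et2NH, 120 °C
Reagents that add atoms: none
Why: Zerovalent palladium formed in situ from PdCl2(dppf) inserts into the C3'–I bond of 13, CO insertion gives the aroylpalladium species, and copper-free coupling with the amine-activated alkyne 15 gives the ortho-hydroxyaryl ynone 16 (bonds C4a''–C4'' and C4''–C3''); diethylamine then adds to the ynone to give enaminone 17, and the phenol oxygen displaces the amine at C2'' (bond O1''–C2''). The closest known reaction type is the palladium-catalysed carbonylative annulation of ortho-iodophenols with terminal arylacetylenes in a secondary amine, which gives flavones. Ring C'' closes in a formal 6-endo mode (6-endo-trig addition–elimination on 17, equivalent overall to 6-endo-dig attack on 16), and no stereocenter is formed. The step needs the six-membered flavone and not the five-membered aurone (5-exo-dig), which the secondary amine secures by diverting the ynone through the enaminone before the phenol attacks; it also needs carbonylative over direct alkynylation, which the absence of copper, the CO pressure and the fast CO insertion of an electron-rich aryl–palladium bond favour. Only the phenol flanked by iodine and the biaryl bond can cyclise, because O5'' is benzylated, the second resorcinol hydroxyl is not ortho to iodine and the ring A hydroxyl is chelated and remote, so only the 8''-linked flavone should form. The step is run before the base-sensitive C2 stereocenter exists, so the hot amine cannot harm it.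

Step 11
Reactants: 18 8-[3-acetyl-4,6-bis(benzyloxy)-2-hydroxyphenyl]-5-(benzyloxy)-2-[4-(benzyloxy)phenyl]-7-hydroxy-4H-chromen-4-one
Product: 19 8-[3-acetyl-4,6-bis(benzyloxy)-2-hydroxyphenyl]-5,7-bis(benzyloxy)-2-[4-(benzyloxy)phenyl]-4H-chromen-4-one
Conditions: BnBr (1.1 eq), K2CO3 (1.5 eq), DMF, rt
Reagents that add atoms: benzyl bromide, BrCc1ccccc1
Why: Williamson etherification selective for the acidic, non-chelated 7''-hydroxyl, which would otherwise quench the basic catalyst of step 13; the ring A hydroxyl is chelated to the acetyl group and flanked on both sides, so it should stay free as in step 1.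

Step 12
Reactants: 19 8-[3-acetyl-4,6-bis(benzyloxy)-2-hydroxyphenyl]-5,7-bis(benzyloxy)-2-[4-(benzyloxy)phenyl]-4H-chromen-4-one; 20 4-(benzyloxy)benzaldehyde
Product: 22 8-[4,6-bis(benzyloxy)-3-[(2E)-3-[4-(benzyloxy)phenyl]prop-2-enoyl]-2-hydroxyphenyl]-5,7-bis(benzyloxy)-2-[4-(benzyloxy)phenyl]-4H-chromen-4-one, via aldol adduct 21 (not isolated)
Conditions: 20 (1.5 eq), KOH (50% aq.), EtOH/THF, rt; cold acidification
Reagents that add atoms: none
Why: Claisen–Schmidt condensation: aldol addition of the methyl ketone enolate to the non-enolisable aldehyde and E1cB dehydration give the E-enone, which rests as the chalcone phenoxide in strong base and does not cyclise there, while the flavone tolerates cold alkali; cold acidification and prompt chromatography should keep racemic flavanone out of step 13.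

Step 13
Reactants: 22 8-[4,6-bis(benzyloxy)-3-[(2E)-3-[4-(benzyloxy)phenyl]prop-2-enoyl]-2-hydroxyphenyl]-5,7-bis(benzyloxy)-2-[4-(benzyloxy)phenyl]-4H-chromen-4-one
Product: 23 (2S)-5,7-bis(benzyloxy)-2-[4-(benzyloxy)phenyl]-8-[5,7-bis(benzyloxy)-2-[4-(benzyloxy)phenyl]-4-oxo-4H-chromen-8-yl]-2,3-dihydro-4H-chromen-4-one
Conditions: 1-[3,5-bis(trifluoromethyl)phenyl]-3-(9-deoxy-epi-quinidin-9-yl)thiourea (15 mol%), toluene, 0 °C, stopped at full conversion
Reagents that add atoms: none
Why: Intramolecular oxa-Michael addition (6-endo-trig) of the 2'-hydroxychalcone under bifunctional cinchona thiourea catalysis, a known way to close flavanones: the quinuclidine nitrogen activates the phenol, the thiourea binds the enone carbonyl, and the chiral pocket is to direct the oxygen to the Si face of the β-carbon, which gives 2S.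

Step 14
Reactants: 23 (2S)-5,7-bis(benzyloxy)-2-[4-(benzyloxy)phenyl]-8-[5,7-bis(benzyloxy)-2-[4-(benzyloxy)phenyl]-4-oxo-4H-chromen-8-yl]-2,3-dihydro-4H-chromen-4-one
Product: 24 (2S)-5,7-dihydroxy-2-(4-hydroxyphenyl)-8-[5,7-dihydroxy-2-(4-hydroxyphenyl)-4-oxo-4H-chromen-8-yl]-2,3-dihydro-4H-chromen-4-one (CNP0339995.1)
Conditions: H2 (1 atm), 10% Pd/C, THF/MeOH, rt, stopped after uptake of six equivalents
Reagents that add atoms: none
Why: Hydrogenolysis of the six aryl benzyl ethers under neutral conditions, which should leave the C2 stereocenter (no base, no ring opening), the flavone double bond and the aryl ketones untouched.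

**Compound list**

1 | 2,4,6-trihydroxyacetophenone | CC(=O)c1c(O)cc(O)cc1O | starting material
2 | 1-[2,4-bis(benzyloxy)-6-hydroxyphenyl]ethanone | CC(=O)c1c(O)cc(OCc2ccccc2)cc1OCc1ccccc1 | intermediate
3 | 1-[4,6-bis(benzyloxy)-2-hydroxy-3-iodophenyl]ethanone | CC(=O)c1c(O)c(I)c(OCc2ccccc2)cc1OCc1ccccc1 | intermediate
4 | 1-[4,6-bis(benzyloxy)-3-iodo-2-(methoxymethoxy)phenyl]ethanone | CC(=O)c1c(OCOC)c(I)c(OCc2ccccc2)cc1OCc1ccccc1 | intermediate
5 | phloroglucinol | Oc1cc(O)cc(O)c1 | starting material
6 | 3,5-bis(methoxymethoxy)phenol | COCOc1cc(O)cc(OCOC)c1 | intermediate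
7 | 1-(benzyloxy)-3,5-bis(methoxymethoxy)benzene | COCOc1cc(OCc2ccccc2)cc(OCOC)c1 | intermediate
8 | [4-(benzyloxy)-2,6-bis(methoxymethoxy)phenyl]lithium | [Li]c1c(OCOC)cc(OCc2ccccc2)cc1OCOC | intermediate
9 | lithium [4-(benzyloxy)-2,6-bis(methoxymethoxy)phenyl]trimethoxyborate | [Li+].CO[B-](OC)(OC)c1c(OCOC)cc(OCc2ccccc2)cc1OCOC | intermediate
10 | [4-(benzyloxy)-2,6-bis(methoxymethoxy)phenyl]boronic acid | OB(O)c1c(OCOC)cc(OCc2ccccc2)cc1OCOC | intermediate
11 | 3-acetyl-4,4',6-tris(benzyloxy)-2,2',6'-tris(methoxymethoxy)biphenyl | CC(=O)c1c(OCOC)c(-c2c(OCOC)cc(OCc3ccccc3)cc2OCOC)c(OCc2ccccc2)cc1OCc1ccccc1 | intermediate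
12 | 3-acetyl-4,4',6-tris(benzyloxy)-2,2',6'-trihydroxybiphenyl | CC(=O)c1c(O)c(-c2c(O)cc(OCc3ccccc3)cc2O)c(OCc2ccccc2)cc1OCc1ccccc1 | intermediate
13 | 3-acetyl-4,4',6-tris(benzyloxy)-2,2',6'-trihydroxy-3'-iodobiphenyl | CC(=O)c1c(O)c(-c2c(O)c(I)c(OCc3ccccc3)cc2O)c(OCc2ccccc2)cc1OCc1ccccc1 | intermediate
14 | carbon monoxide | [C-]#[O+] | starting material
15 | 1-(benzyloxy)-4-ethynylbenzene | C#Cc1ccc(OCc2ccccc2)cc1 | starting material
16 | 1-[3-(3-acetyl-4,6-bis(benzyloxy)-2-hydroxyphenyl)-6-(benzyloxy)-2,4-dihydroxyphenyl]-3-[4-(benzyloxy)phenyl]prop-2-yn-1-one (ynone) | CC(=O)c1c(O)c(-c2c(O)c(C(=O)C#Cc3ccc(OCc4ccccc4)cc3)c(OCc3ccccc3)cc2O)c(OCc2ccccc2)cc1OCc1ccccc1 | intermediate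
17 | 1-[3-(3-acetyl-4,6-bis(benzyloxy)-2-hydroxyphenyl)-6-(benzyloxy)-2,4-dihydroxyphenyl]-3-[4-(benzyloxy)phenyl]-3-(diethylamino)prop-2-en-1-one (enaminone) | CC(=O)c1c(O)c(-c2c(O)c(C(=O)C=C(N(CC)CC)c3ccc(OCc4ccccc4)cc3)c(OCc3ccccc3)cc2O)c(OCc2ccccc2)cc1OCc1ccccc1 | intermediate
18 | 8-[3-acetyl-4,6-bis(benzyloxy)-2-hydroxyphenyl]-5-(benzyloxy)-2-[4-(benzyloxy)phenyl]-7-hydroxy-4H-chromen-4-one | CC(=O)c1c(O)c(-c2c(O)cc(OCc3ccccc3)c3c(=O)cc(-c4ccc(OCc5ccccc5)cc4)oc23)c(OCc2ccccc2)cc1OCc1ccccc1 | intermediate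
19 | 8-[3-acetyl-4,6-bis(benzyloxy)-2-hydroxyphenyl]-5,7-bis(benzyloxy)-2-[4-(benzyloxy)phenyl]-4H-chromen-4-one | CC(=O)c1c(O)c(-c2c(OCc3ccccc3)cc(OCc3ccccc3)c3c(=O)cc(-c4ccc(OCc5ccccc5)cc4)oc23)c(OCc2ccccc2)cc1OCc1ccccc1 | intermediate
20 | 4-(benzyloxy)benzaldehyde | O=Cc1ccc(OCc2ccccc2)cc1 | starting material
21 | 8-[4,6-bis(benzyloxy)-3-[3-[4-(benzyloxy)phenyl]-3-hydroxypropanoyl]-2-hydroxyphenyl]-5,7-bis(benzyloxy)-2-[4-(benzyloxy)phenyl]-4H-chromen-4-one (aldol adduct, carbinol centre uncontrolled) | O=C(CC(O)c1ccc(OCc2ccccc2)cc1)c1c(O)c(-c2c(OCc3ccccc3)cc(OCc3ccccc3)c3c(=O)cc(-c4ccc(OCc5ccccc5)cc4)oc23)c(OCc2ccccc2)cc1OCc1ccccc1 | intermediate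
22 | 8-[4,6-bis(benzyloxy)-3-[(2E)-3-[4-(benzyloxy)phenyl]prop-2-enoyl]-2-hydroxyphenyl]-5,7-bis(benzyloxy)-2-[4-(benzyloxy)phenyl]-4H-chromen-4-one | O=C(/C=C/c1ccc(OCc2ccccc2)cc1)c1c(O)c(-c2c(OCc3ccccc3)cc(OCc3ccccc3)c3c(=O)cc(-c4ccc(OCc5ccccc5)cc4)oc23)c(OCc2ccccc2)cc1OCc1ccccc1 | intermediate
23 | (2S)-5,7-bis(benzyloxy)-2-[4-(benzyloxy)phenyl]-8-[5,7-bis(benzyloxy)-2-[4-(benzyloxy)phenyl]-4-oxo-4H-chromen-8-yl]-2,3-dihydro-4H-chromen-4-one | O=C1C[C@@H](c2ccc(OCc3ccccc3)cc2)Oc2c1c(OCc1ccccc1)cc(OCc1ccccc1)c2-c1c(OCc2ccccc2)cc(OCc2ccccc2)c2c(=O)cc(-c3ccc(OCc4ccccc4)cc3)oc12 | intermediate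
24 | (2S)-5,7-dihydroxy-2-(4-hydroxyphenyl)-8-[5,7-dihydroxy-2-(4-hydroxyphenyl)-4-oxo-4H-chromen-8-yl]-2,3-dihydro-4H-chromen-4-one | O=C1C[C@@H](c2ccc(O)cc2)Oc2c1c(O)cc(O)c2-c1c(O)cc(O)c2c(=O)cc(-c3ccc(O)cc3)oc12 | target

**Step count**

Total: 14 steps. Longest linear sequence: 11 steps (steps 1–3 and 7–14, or steps 4–6 and 7–14).

**Steps most likely to fail**

Step 10. Oxidative addition into a C–I bond flanked by two oxygen substituents on an electron-rich ring may be slow. That would leave room for loss of iodine by protonolysis, for capture of the aroylpalladium species by diethylamine, or for direct alkynylation followed by furan closure. The fallback builds the flavone first and makes the biaryl bond with it; it sets out from 4 and comes back at 19. Commercial apigenin is benzylated at all three hydroxyls (BnBr, K2CO3, DMF, 80 °C) to 5,7-bis(benzyloxy)-2-[4-(benzyloxy)phenyl]-4H-chromen-4-one F1. Iodination with NIS and catalytic CF3CO2H in MeCN, which for 5,7-dialkoxyflavones goes to C8, should give 5,7-bis(benzyloxy)-2-[4-(benzyloxy)phenyl]-8-iodo-4H-chromen-4-one F2. Miyaura borylation (B2pin2, PdCl2(dppf), KOAc, dioxane, 90 °C) should give the 8-(4,4,5,5-tetramethyl-1,3,2-dioxaborolan-2-yl)flavone F3. Suzuki–Miyaura coupling of F3 with 4 (Pd(OAc)2, SPhos, K3PO4, toluene/H2O, 100 °C) should give 8-[3-acetyl-4,6-bis(benzyloxy)-2-(methoxymethoxy)phenyl]-5,7-bis(benzyloxy)-2-[4-(benzyloxy)phenyl]-4H-chromen-4-one F4. Removal of the MOM group (3 M HCl, MeOH/THF, 45 °C) then gives 19. Steps 4–6 and 8–11 are not needed on this path.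

Step 7. Protodeboronation of the 2,6-dialkoxyarylboronic acid 10 in hot aqueous base may outrun transmetalation, and reductive elimination at the tetra-ortho-substituted centre may be slow. The fallback is a Negishi coupling, which has no protonolysis pathway under anhydrous conditions; it sets out from 7 and 4 and comes back at 11. Aryllithium 8, made from 7 as in step 6, is treated with ZnCl2 in THF to give [4-(benzyloxy)-2,6-bis(methoxymethoxy)phenyl]zinc chloride F5. F5 is coupled with 4 (Pd2(dba)3, RuPhos, THF/NMP, 70 °C); the arylzinc reagent tolerates the methyl ketone, and the product is 11.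

Step 13. Facial selectivity in the oxa-Michael closure may be poor, reversible ring opening under the basic catalyst may erode the enantiomeric purity, and one sense of the biaryl axis may be mismatched with the catalyst. The fallback sets C2 by an irreversible C–C bond formation; it sets out from 19 and comes back at 23. Heating 19 with N,N-dimethylformamide dimethyl acetal (toluene, 90 °C) should give 8-[4,6-bis(benzyloxy)-3-[(2E)-3-(dimethylamino)prop-2-enoyl]-2-hydroxyphenyl]-5,7-bis(benzyloxy)-2-[4-(benzyloxy)phenyl]-4H-chromen-4-one F6. Acid (conc. HCl, CH2Cl2, rt) closes it to 5,7-bis(benzyloxy)-8-[5,7-bis(benzyloxy)-2-[4-(benzyloxy)phenyl]-4-oxo-4H-chromen-8-yl]-4H-chromen-4-one F7. Rhodium-catalysed enantioselective 1,4-addition of 4-(benzyloxy)phenylboronic acid to the chromone ([Rh(OH)(cod)]2, electron-poor atropisomeric diphosphine MeO-F12-BIPHEP in the enantiomer that gives 2S, toluene, rt to 50 °C) should give 23. The flavone unit, whose β-carbon is fully substituted, should not react.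

**Further compounds**

F1 | step 10 | 5,7-bis(benzyloxy)-2-[4-(benzyloxy)phenyl]-4H-chromen-4-one | O=c1cc(-c2ccc(OCc3ccccc3)cc2)oc2cc(OCc3ccccc3)cc(OCc3ccccc3)c12
F2 | step 10 | 5,7-bis(benzyloxy)-2-[4-(benzyloxy)phenyl]-8-iodo-4H-chromen-4-one | O=c1cc(-c2ccc(OCc3ccccc3)cc2)oc2c(I)c(OCc3ccccc3)cc(OCc3ccccc3)c12
F3 | step 10 | 5,7-bis(benzyloxy)-2-[4-(benzyloxy)phenyl]-8-(4,4,5,5-tetramethyl-1,3,2-dioxaborolan-2-yl)-4H-chromen-4-one | O=c1cc(-c2ccc(OCc3ccccc3)cc2)oc2c(B3OC(C)(C)C(C)(C)O3)c(OCc3ccccc3)cc(OCc3ccccc3)c12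
F4 | step 10 | 8-[3-acetyl-4,6-bis(benzyloxy)-2-(methoxymethoxy)phenyl]-5,7-bis(benzyloxy)-2-[4-(benzyloxy)phenyl]-4H-chromen-4-one | CC(=O)c1c(OCOC)c(-c2c(OCc3ccccc3)cc(OCc3ccccc3)c3c(=O)cc(-c4ccc(OCc5ccccc5)cc4)oc23)c(OCc2ccccc2)cc1OCc1ccccc1
F5 | step 7 | [4-(benzyloxy)-2,6-bis(methoxymethoxy)phenyl]zinc chloride | Cl[Zn]c1c(OCOC)cc(OCc2ccccc2)cc1OCOC
F6 | step 13 | 8-[4,6-bis(benzyloxy)-3-[(2E)-3-(dimethylamino)prop-2-enoyl]-2-hydroxyphenyl]-5,7-bis(benzyloxy)-2-[4-(benzyloxy)phenyl]-4H-chromen-4-one | CN(C)/C=C/C(=O)c1c(O)c(-c2c(OCc3ccccc3)cc(OCc3ccccc3)c3c(=O)cc(-c4ccc(OCc5ccccc5)cc4)oc23)c(OCc2ccccc2)cc1OCc1ccccc1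
F7 | step 13 | 5,7-bis(benzyloxy)-8-[5,7-bis(benzyloxy)-2-[4-(benzyloxy)phenyl]-4-oxo-4H-chromen-8-yl]-4H-chromen-4-one | O=c1ccoc2c1c(OCc1ccccc1)cc(OCc1ccccc1)c2-c1c(OCc2ccccc2)cc(OCc2ccccc2)c2c(=O)cc(-c3ccc(OCc4ccccc4)cc3)oc12
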